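(The data were generated by integration for an exercise, and the scatter is random.)

Time is what this flask runs on: 8.0 d at one temperature, closed and stirred, with nothing added once it has started.

| flask | starting material | second substrate | free enzyme | remark | time |
|---|---|---|---|---|---|
| north-west | 20 mM | 0.95 equiv | 0.0085 mol% | run made earlier |  |
| north-east | 20 mM | 0.95 equiv | 0.013 mol% | run made earlier |  |
| south-west | 30 mM | 0.95 equiv | 0.017 mol% | run made earlier |  |
| flask | 20 mM | 0.950 equiv | 0.017 mol% |  | 8.0 d |

- north-west (time / d: target / %): 0.833: 8.3; 1.67: 16.8; 4.00: 35.1; 10.0: 68.2
- north-east (time / d: target / %): 0.833: 13.2; 1.67: 24.0; 4.00: 49.6; 10.0: 82.5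
- south-west (time / d: target / %): 0.833: 21.1; 1.67: 38.9; 4.00: 71.8; 10.0: 94.0

(standard deviation of a reading: 0.5 percentage points)

* how much target there is at 8.0 d, in percent of the starting material charged
* concentration of first product in solution at 8.0 d, in percent of saturation

The north-west and north-east runs, both at 20 mM, lie on one curve against loading times time, so I use that product as the clock. By that clock the flask ends a little beyond the last north-east reading, so I expect slightly more target than its 82.5%. Leave the second substrate at 0.950 equiv: it is the limiting reagent.

What to watch is the other product. I assume each target releases one first product, so dividing the two rates removes time: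

first product made = target share × starting material = 82.5% × 20 mM = 16.5 mM

This first product made is my estimate for the flask, reckoned at the last north-east reading, and it counts dissolved and undissolved alike. I read no solubility from these readings, so I commit to no saturation figure.

The forecast says 83.8% target and 70% of saturation, “which is a loose guess”.

The flask gives 83.7% target, with first product at 100% of saturation.

    starting material + free enzyme ⇌ first complex (K = 29.0 /M, k = 140 /M/s)
    first complex ⇌ loaded enzyme + first product (K = 0.450 M, k = 0.110 /s)
    second substrate + loaded enzyme ⇌ second complex (K = 27.0 /M, k = 250 /M/s)
    second complex → free enzyme + target (k = 0.0650 /s)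
    crystals ⇌ first product, rate k5*(cs5 - [first product]) while solid is left; crystals form when [first product] > cs5 (solubility = 9.00 mM, k = 0.00310 /s)

In the flask, dissolved first product stands at 9.01 mM at 4.00 d and still at 9.00 mM at 8.00 d, when the rate of making it over the rate of using it up, each step net, is 0.999. Crystals hold 7.73 mM at that time, so dissolved and crystals together come to 16.7 mM, against the 16.5 mM I reckoned. The same reckoning for the neighbour flask with 12 mM of starting material and 69.7% target gives 8.36 mM, and that neighbour holds 8.36 mM dissolved and crystals of 0 mM.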